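Conventions: labdane numbering (C1–C20) is used for the diterpene half, also for its early monocyclic precursors, and primed eudesmane numbering for the sesquiterpene half. β is the face of the angular methyl group (C20 or C14').

## Analysis of the target

- Target 36 is an ether between two terpenoid alcohols: O15 of a labda-8(17),13E-dien-19-oic acid (the isocupressic acid skeleton) is bonded to the tertiary C4' of eudesmane-4α,11-diol.
- The labdane half is a trans-decalin (rings A and B) with four stereocentres. C10 carries the β-methyl C20, C5 and C9 carry α-hydrogens, and C4 is quaternary with an equatorial α-methyl (C18) and an axial β-carboxyl (C19) that is 1,3-diaxial to C20. C8 bears an exocyclic methylene and the C9 side chain ends in an (E)-trisubstituted C13=C14 allylic ether.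
- The eudesmane half is a second trans-decalin with four stereocentres: the oxygen on C4' is α (equatorial), its methyl is β, and C7' carries an equatorial 2-hydroxyprop-2-yl group. Three of these centres (C5', C7', C10') are already present in β-eudesmol 30.
- Sensitive groups are the allylic tertiary ether (ionises under acid), the 8(17)-methylene (moves into the ring under acid), the free tertiary alcohol (dehydrates) and the C19 carboxyl, whose esters are axial and neopentyl and resist attack at the carbonyl.
- Three things make the synthesis hard: the quaternary C4 with its larger substituent axial; a C–O bond between a hindered tertiary oxygen and an allylic carbon in a fragment with a second tertiary hydroxyl; and two isolated alkenes in the labdane that forbid late hydrogenation or hydroboration.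
- The strategy rests on the position of C4 in ring A: it is bonded to C5 and stands 1,4 to C1. If C19 is tied back to an oxygen on C1 as a δ-lactone fused to ring B, and C1 carries a vinyl group (the future C2 and C3), a [3,3] shift of the lactone enolate forms C3–C4, closes ring A and leaves the carboxyl on the β-face of C4, with the configuration dictated by the C1 carbinol.

## Retrosynthetic reasoning

**36 to 35.** Only two silicon-based groups are removed at the end. The carboxyl is carried as a 2-(trimethylsilyl)ethyl ester because the axial C19 ester cannot be saponified under conditions the allylic ether survives, whereas fragmentation started at silicon ignores the hindrance. The silyl ether on O11' falls in the same operation.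

**35 to 29 and 33.** The ether is cut at O–C15. The other C–O bond (C4'–O) is tertiary and could only be made by cation capture, whereas C15 is a primary allylic carbon open to SN2 attack by the alkoxide of 33. The cut gives two fragments of similar size and postpones the union to the penultimate step.

**33 to 32, 31 and 30.** The oxygen on C4' is introduced by formal Markovnikov hydration of the exocyclic alkene of 30 in two steps, α-face epoxidation and hydride opening. This fixes C4' and, after prior silylation of O11' (31), leaves the C4' hydroxyl as the only free one.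

**29 to 28, 27 and 26.** C13=C14 is cut by an olefination of methyl ketone 26 with a stabilised phosphonate carbanion. This builds the (E)-trisubstituted alkene after all hydroboration and hydrogenation chemistry is over. Reduction and bromination adjust C15.

**26 to 25, 24, 23 and 22.** C8=C17 comes from methylenation of ketone 24. The C8 oxygen comes from hydroboration of the Δ8 alkene 22, which at the same time places hydrogen on the α-face of C9. The C13 carbonyl is carried as a dioxolane through these steps.

**22 to 19 and 20.** C9–C11 is cut as an sp2–sp3 coupling between enol triflate 19 and the primary borane 21 made from 20. The ketone in 18 can enolise only toward C8, so the position of the alkene is unambiguous.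

**19 to 18, 17 and 15.** These are functional group changes only. The C1=C2 alkene left by the key step is hydrogenated here, while it is still the only alkene.

**15 to 12 (key disconnection).** C3–C4 is cut and C1–O reconnected, which turns ring A into the vinyl-substituted δ-lactone 12. The forward step must close ring A, make C4 quaternary and set its configuration in one event. Cutting here rather than alkylating a ring A ester enolate ties the C4 configuration to a stereocentre (C1) that is easier to set and to verify.

**12 to 11, 7 and 8.** The lactone C–O bond and C10–C1 are cut together: an aldol of the C9/C10 enolate with 8 gives a carbinol that lactonises onto the ester. The enolate is generated regiospecifically by conjugate hydride addition to the exocyclic enone 7, which also creates the C20 methyl. The electrophile enters anti to the substituent on C5, giving the trans relationship of C1 and C4 that the trans-fused lactone needs.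

**7 to 5, 4, 2 and 3; 2 to 1.** C4–C5 is cut as a catalytic enantioselective Mukaiyama–Michael addition of ketene acetal 2 to 3, the only reaction in the labdane half that takes its configuration from a catalyst. The silyl enol ether 4 preserves the regiochemistry so that C10 can be aminomethylated (5) and unmasked as the enone 7. A route that creates the quaternary C10 first, by desymmetrising a symmetrical 1,3-diketone, was not taken. C5 would then have to be set next to a carbon whose two substituents (methyl and a three-carbon chain) hardly differ. Setting C5 first and letting the electrophile enter anti to it uses a strong and well-understood bias.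

## Alternatives that were turned down

**Alternative 1:** oxidative radical bicyclisation.
- Disconnection: C4–C5 and C9–C10 are cut, which unfolds rings A and B into the acyclic (E,E)-dienyl α-methyl β-keto ester A2, carrying an 8-phenylmenthyl ester group.
- Forward key step: a trivalent manganese carboxylate oxidises the β-keto ester to the C4 radical. It closes ring A by 6-endo attack on C5, the C10 radical closes ring B on C9, and a divalent copper co-oxidant turns the C8 radical into the 8(17)-methylene, giving A1.
- For it: two rings, four stereocentres and the exocyclic alkene arise in one step from a linear precursor. On ring construction it is clearly more economical than the chosen route, which needs ten steps from ring B to the methylene.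
- Against it: the sense at C4 rests on an ester auxiliary acting on a planar radical, which is a weaker control element than a cyclic transition state. The auxiliary sits on the axial ester that is hardest to cleave. The C3 ketone must be removed in the presence of the exocyclic alkene. The copper-mediated elimination can also give endocyclic isomers. The C12 acetate still needs the four remaining side-chain carbons and the ether.
- Comparison: the chosen strategy gives up the one-step bicyclisation. In return C4 is fixed by chirality transfer inside a rigid bicycle, there is no auxiliary on C19 and no extra oxygen on C3.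

**Alternative 2:** interrupted Cope cyclisation of elemol with ether capture.
- Disconnection: on the eudesmane half, C2'–C3' and C4'–O are cut, leading back to elemol A4 and prenol A5.
- Forward key step: a dicationic divalent platinum catalyst activates the vinyl group of A4, the isopropenyl terminus C3' closes ring A', and A5 traps the C4' cation to give A3.
- For it: it forms the most hindered bond of the target, the tertiary C4'–O ether, together with a ring and from a cheap terpene. On that bond it is stronger than the Williamson reaction used here.
- Against it: it solves only the sesquiterpene half. The internal C11' hydroxyl competes with A5 for the cation. The axial or equatorial sense of capture at C4' is not secured. The C1'=C2' alkene must later be hydrogenated next to the prenyl alkene. The prenyl group then needs (E)-selective allylic oxidation and an sp3–sp3 coupling to C11 of a labdane that still has to be made, including its quaternary C4.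
- Comparison: the chosen strategy starts from 30, which already contains the eudesmane skeleton, sets C4' by epoxidation and hydride opening, and spends its key step on the labdane quaternary centre.

**Alternative 3:** alkyne carboalumination and alkoxymethylation.
- Disconnection: C13–C16 and C14–C15 are cut, leading to the labdane alkyne A7 and the chloromethyl ether A8 (made from 33).
- Forward key step: zirconocene-catalysed methylalumination of A7 adds methyl and aluminium syn across the alkyne, and the derived alkenylalanate displaces chloride from A8 to give A6.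
- For it: the (E)-alkene is formed with complete stereocontrol and the ether linkage is completed without SN2 chemistry at a hindered alkoxide. One step replaces four of the present route (olefination, reduction, bromination, etherification) and avoids their E/Z separation. On the side chain it is the stronger plan.
- Against it: it is an endgame only, and A7 presupposes the whole bicyclic core with C4 in place. A8 is a chloromethyl ether of a tertiary alcohol and ionises easily. A Lewis acidic alane must tolerate the 8(17)-alkene, and the C19 methyl ester in A6 is the kind of ester that is hard to remove at the end.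
- Comparison: the chosen strategy answers the question that this alternative leaves open, the construction of ring A with its quaternary centre, and keeps the side-chain steps individually conventional.

Key step: step 7

Assumptions: the carbon α to the ester (later C4) is carried as an uncontrolled mixture of epimers through 4–12, which is harmless because step 7 makes it planar; and the (R)-proline-derived boron catalyst in step 2 is taken to give (1R)-4, its antipode being used if the sense proves opposite.

## Route

Step 1
Reactants: 1 methyl propionate
Product: 2 (E)-1-methoxy-1-(trimethylsilyloxy)prop-1-ene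
Conditions: LiN(i-Pr)2, THF, −78 °C; Me3SiCl, −78 °C to rt; distil
Reagents that add atoms: chlorotrimethylsilane, C[Si](C)(C)Cl
Why: Kinetic ester deprotonation and O-silylation of the enolate (Ireland conditions) give the ketene acetal; its geometry is immaterial because the carbon concerned (later C4) becomes planar again in step 7.

Step 2
Reactants: 2 (E)-1-methoxy-1-(trimethylsilyloxy)prop-1-ene; 3 cyclohex-2-en-1-one
Product: 4 methyl 2-[(1R)-3-(trimethylsilyloxy)cyclohex-2-en-1-yl]propanoate
Conditions: oxazaborolidinium catalyst [(R)-diphenylprolinol-derived B-(o-tolyl)oxazaborolidine protonated by HNTf2, 20 mol%], Ph3P=O (25 mol%), toluene, −20 °C; non-aqueous work-up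
Reagents that add atoms: none
Why: Catalytic enantioselective Mukaiyama–Michael addition: the chiral boron Lewis acid binds the enone carbonyl and shields one face of the β-carbon, so C4–C5 should form with (R)-configuration at the ring carbon (C5, H on the future α-face); silyl transfer to the enolate oxygen leaves the C9=C10 enol ether, which fixes where the next electrophile goes.

Step 3
Reactants: 4 methyl 2-[(1R)-3-(trimethylsilyloxy)cyclohex-2-en-1-yl]propanoate
Product: 5 methyl 2-[(1R)-2-[(dimethylamino)methyl]-3-oxocyclohexyl]propanoate
Conditions: Me2N=CH2+ I−, CH2Cl2, rt; aq. NaHCO3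
Reagents that add atoms: N,N-dimethylmethyleneiminium iodide, C=[N+](C)C.[I-]
Why: Mannich reaction of a silyl enol ether with a preformed iminium salt occurs only at the enol carbon, so the carbon that becomes C20 is placed on C10 without regiochemical ambiguity; the configuration at C10 does not matter because step 4 removes it.

Step 4
Reactants: 5 methyl 2-[(1R)-2-[(dimethylamino)methyl]-3-oxocyclohexyl]propanoate
Product: 7 methyl 2-[(1S)-2-methylidene-3-oxocyclohexyl]propanoate, via methiodide 6 (not isolated)
Conditions: MeI, MeOH, rt; then aq. NaHCO3/CH2Cl2, rt; used at once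
Reagents that add atoms: none
Why: Exhaustive methylation makes the amine a leaving group and mild base induces E1cB (Hofmann-type) elimination to the exocyclic enone; bicarbonate is too weak to move the double bond into the ring, which would erase C5.

Step 5
Reactants: 7 methyl 2-[(1S)-2-methylidene-3-oxocyclohexyl]propanoate; 8 acrolein
Product: 11 (1R,4aS,8aR)-1-ethenyl-4,8a-dimethyloctahydro-1H-isochromene-3,8-dione, via lithium enolate 9 (not isolated), via aldol hydroxy ester 10 (not isolated)
Conditions: LiBH(s-Bu)3, THF, −78 °C; acrolein, −78 °C; AcOH; then camphorsulfonic acid (cat.), CH2Cl2, rt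
Reagents that add atoms: none
Why: Reductive aldol: conjugate hydride addition to the unhindered methylene gives the tetrasubstituted enolate 9 regiospecifically and creates the C20 methyl; acrolein then adds 1,2 at C10 anti to the pseudo-axial C5 substituent (C1 trans to C4), and a chair Zimmerman–Traxler transition state with the vinyl group equatorial should give the (1R)-carbinol, which places the vinyl group trans to C20 once the ring is closed. Acid closes the trans-fused δ-lactone with loss of methanol, which also blocks retro-aldol.

Step 6
Reactants: 11 (1R,4aS,8aR)-1-ethenyl-4,8a-dimethyloctahydro-1H-isochromene-3,8-dione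
Product: 12 (1R,4aS,8aR)-1-ethenyl-8,8-(ethylenedioxy)-4,8a-dimethyloctahydro-1H-isochromen-3-one
Conditions: Me3SiOCH2CH2OSiMe3, Me3SiOTf (cat.), CH2Cl2, −78 to −20 °C
Reagents that add atoms: 1,2-bis(trimethylsilyloxy)ethane, C[Si](C)(C)OCCO[Si](C)(C)C
Why: Noyori ketalisation works at low temperature on ketones next to a quaternary carbon and leaves the lactone and its allylic C–O bond alone; the dioxolane removes the only other enolisable carbonyl before step 7.

Step 7
Reactants: 12 (1R,4aS,8aR)-1-ethenyl-8,8-(ethylenedioxy)-4,8a-dimethyloctahydro-1H-isochromen-3-one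
Product: 15 (1S,4aS,8aR)-5,5-(ethylenedioxy)-1,4a-dimethyl-1,2,4a,5,6,7,8,8a-octahydronaphthalene-1-carboxylic acid, via silyl ketene acetal 13 (not isolated), via silyl ester 14 (not isolated)
Conditions: LiN(i-Pr)2, THF/HMPA, −78 °C; t-BuMe2SiCl, −78 °C to rt; then toluene, 105 °C; then THF/H2O (pH 5 buffer), rt
Reagents that add atoms: none
Why: LiN(i-Pr)2 removes the only α-hydrogen of the lactone (C4–H) and the enolate is O-silylated to the cyclic silyl ketene acetal 13, in which C4 and the vinyl terminus C3 stand 1,4 across the six-membered ring. On heating, a concerted suprafacial [3,3]-sigmatropic shift (Ireland–Claisen) forms C3–C4 while C1–O breaks; the closest known reaction type is the Claisen ring contraction of lactone silyl ketene acetals that carry a vinyl group on the carbinol carbon. Ring A closes within the six-atom array C3–C2–C1–O–C19–C4: because the ketene acetal double bond and the breaking C–O bond both lie in the lactone ring, the array is forced into a boat resembling a bicyclo[2.2.2]octane with C1 and C4 as bridgeheads, and the lactone contracts to the cyclohexene (C1=C2) with C19 expelled as the silyl ester 14. The only new stereocentre, C4, is controlled by the C1 carbinol (chirality transfer): the vinyl group is axial on the α-face, so C3 can reach only the α-face of C4, the methyl stays equatorial (α) and the carboxyl is left on the β-face, axial and cis to C20, while the C1 centre is consumed. The step needs O- rather than C-silylation (favoured by the hard silyl chloride in THF/HMPA) and a single boat: the trans ring fusion fixes C5 and C10, the dioxolane offers no second enolate, and both C4 epimers of 12 converge on one ketene acetal. The 1β-vinyl epimer could not reach C4 through this boat, which is why 12 has to be diastereomerically pure at C1. The labile silyl ester is hydrolysed on work-up without touching the dioxolane.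

Step 8
Reactants: 15 (1S,4aS,8aR)-5,5-(ethylenedioxy)-1,4a-dimethyl-1,2,4a,5,6,7,8,8a-octahydronaphthalene-1-carboxylic acid
Product: 17 (1S,4aS,8aR)-1,4a-dimethyl-5-oxodecahydronaphthalene-1-carboxylic acid, via saturated ketal acid 16 (not isolated)
Conditions: H2 (1 atm), Pd/C, EtOAc, rt; filter; then 2 M HCl/THF, rt
Reagents that add atoms: water, O
Why: Heterogeneous hydrogenation saturates the only alkene (C1=C2) before any other alkene exists; acetal hydrolysis then frees the C9 ketone, and because the alkene is already gone the acid cannot lactonise onto it.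

Step 9
Reactants: 17 (1S,4aS,8aR)-1,4a-dimethyl-5-oxodecahydronaphthalene-1-carboxylic acid
Product: 18 2-(trimethylsilyl)ethyl (1S,4aS,8aR)-1,4a-dimethyl-5-oxodecahydronaphthalene-1-carboxylate
Conditions: Me3SiCH2CH2OH, PPh3, diisopropyl azodicarboxylate, THF, 0 °C to rt
Reagents that add atoms: 2-(trimethylsilyl)ethanol, C[Si](C)(C)CCO
Why: Mitsunobu esterification alkylates the carboxylate oxygen at the primary carbon of the activated alcohol, so the shielding of the axial neopentyl carboxyl does not matter; this ester is later cleaved at silicon and not at the hindered carbonyl.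

Step 10
Reactants: 18 2-(trimethylsilyl)ethyl (1S,4aS,8aR)-1,4a-dimethyl-5-oxodecahydronaphthalene-1-carboxylate
Product: 19 2-(trimethylsilyl)ethyl (1S,4aS,8aR)-1,4a-dimethyl-5-(trifluoromethylsulfonyloxy)-1,2,3,4,4a,7,8,8a-octahydronaphthalene-1-carboxylate
Conditions: KN(SiMe3)2, THF, −78 °C; PhNTf2, −78 to 0 °C
Reagents that add atoms: N-phenylbis(trifluoromethanesulfonimide), O=S(=O)(N(c1ccccc1)S(=O)(=O)C(F)(F)F)C(F)(F)F
Why: The ketone can enolise only toward C8 because C10 is quaternary, and the ester has no α-hydrogen, so enolate triflation gives a single enol triflate (C8=C9).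

Step 11
Reactants: 19 2-(trimethylsilyl)ethyl (1S,4aS,8aR)-1,4a-dimethyl-5-(trifluoromethylsulfonyloxy)-1,2,3,4,4a,7,8,8a-octahydronaphthalene-1-carboxylate; 20 2-ethenyl-2-methyl-1,3-dioxolane
Product: 22 2-(trimethylsilyl)ethyl 13,13-(ethylenedioxy)-14,15,17-trinorlabd-8-en-19-oate, via alkylborane 21 (not isolated)
Conditions: 20, 9-BBN-H, THF, rt; then 19, PdCl2(dppf) (5 mol%), AsPh3, Cs2CO3, DMF/THF/H2O, rt to 50 °C
Reagents that add atoms: none
Why: B-alkyl Suzuki–Miyaura coupling: anti-Markovnikov hydroboration gives the primary borane 21, whose base-activated ate complex transmetalates to the alkenylpalladium formed by oxidative addition of zerovalent palladium into the C9–O triflate bond, forming C9–C11; the C13 carbonyl stays masked so that step 12 meets a single alkene.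

Step 12
Reactants: 22 2-(trimethylsilyl)ethyl 13,13-(ethylenedioxy)-14,15,17-trinorlabd-8-en-19-oate
Product: 23 2-(trimethylsilyl)ethyl 13,13-(ethylenedioxy)-8α-hydroxy-14,15,17-trinorlabdan-19-oate
Conditions: BH3·THF, THF, 0 °C to rt; then NaOH, H2O2, 0 °C to rt
Reagents that add atoms: hydrogen peroxide, OO
Why: Hydroboration–oxidation: boron adds to the less substituted C8 and hydrogen to C9, syn and from the α-face opposite the axial C20 methyl, which sets H9α (side chain β, equatorial) and the 8α-hydroxyl; oxidation proceeds with retention.

Step 13
Reactants: 23 2-(trimethylsilyl)ethyl 13,13-(ethylenedioxy)-8α-hydroxy-14,15,17-trinorlabdan-19-oate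
Product: 24 2-(trimethylsilyl)ethyl 13,13-(ethylenedioxy)-8-oxo-14,15,17-trinorlabdan-19-oate
Conditions: Dess–Martin periodinane, NaHCO3, CH2Cl2, rt
Reagents that add atoms: none
Why: Buffered Dess–Martin oxidation of the secondary alcohol; C9 becomes epimerisable, but the equatorial β side chain set in step 12 is also the thermodynamic arrangement.

Step 14
Reactants: 24 2-(trimethylsilyl)ethyl 13,13-(ethylenedioxy)-8-oxo-14,15,17-trinorlabdan-19-oate
Product: 25 2-(trimethylsilyl)ethyl 13,13-(ethylenedioxy)-14,15-dinorlabd-8(17)-en-19-oate
Conditions: Ph3PCH3Br, KOt-Bu, THF, rt to 60 °C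
Reagents that add atoms: methyltriphenylphosphonium bromide, C[P+](c1ccccc1)(c1ccccc1)c1ccccc1.[Br-]
Why: Wittig methylenation of the C8 ketone installs C17 as the exocyclic alkene; the non-stabilised ylide leaves the hindered ester and the ketal alone, and any base-mediated equilibration at C9 only reinforces the equatorial side chain.

Step 15
Reactants: 25 2-(trimethylsilyl)ethyl 13,13-(ethylenedioxy)-14,15-dinorlabd-8(17)-en-19-oate
Product: 26 2-(trimethylsilyl)ethyl 13-oxo-14,15-dinorlabd-8(17)-en-19-oate
Conditions: pyridinium p-toluenesulfonate, acetone/H2O, 50 °C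
Reagents that add atoms: water, O
Why: Mild acid-catalysed acetal hydrolysis frees the methyl ketone; the pyridinium salt is too weak an acid to isomerise the 8(17)-alkene or cleave the silylethyl ester.

Step 16
Reactants: 26 2-(trimethylsilyl)ethyl 13-oxo-14,15-dinorlabd-8(17)-en-19-oate
Product: 27 15-ethyl 19-[2-(trimethylsilyl)ethyl] (13E)-labda-8(17),13-diene-15,19-dioate
Conditions: (EtO)2P(O)CH2CO2Et, NaH, THF, 0 °C to reflux; chromatography
Reagents that add atoms: triethyl phosphonoacetate, CCOC(=O)CP(=O)(OCC)OCC
Why: Horner–Wadsworth–Emmons olefination of the methyl ketone; reversible addition lets the ester settle trans to the larger C12 chain, so the (E)-enoate should predominate and the (Z)-isomer is removed by chromatography.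

Step 17
Reactants: 27 15-ethyl 19-[2-(trimethylsilyl)ethyl] (13E)-labda-8(17),13-diene-15,19-dioate
Product: 28 2-(trimethylsilyl)ethyl (13E)-15-hydroxylabda-8(17),13-dien-19-oate
Conditions: i-Bu2AlH (2.2 equiv), CH2Cl2, −78 °C; aq. potassium sodium tartrate
Reagents that add atoms: none
Why: 1,2-Reduction of the unhindered conjugated ethyl ester to the allylic alcohol; the C19 ester is axial and neopentyl and reacts much more slowly at this temperature.

Step 18
Reactants: 28 2-(trimethylsilyl)ethyl (13E)-15-hydroxylabda-8(17),13-dien-19-oate
Product: 29 2-(trimethylsilyl)ethyl (13E)-15-bromolabda-8(17),13-dien-19-oate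
Conditions: CBr4, PPh3, CH2Cl2, 0 °C
Reagents that add atoms: carbon tetrabromide, BrC(Br)(Br)Br
Why: Appel bromination: bromide displaces the alkoxyphosphonium group at the primary allylic carbon by SN2 under neutral conditions that preserve the (E)-alkene and the 8(17)-methylene.

Step 19
Reactants: 30 β-eudesmol
Product: 31 11-(triethylsilyloxy)eudesm-4(15)-ene
Conditions: Et3SiOTf, 2,6-lutidine, CH2Cl2, 0 °C
Reagents that add atoms: triethylsilyl trifluoromethanesulfonate, CC[Si](CC)(CC)OS(=O)(=O)C(F)(F)F
Why: A silyl triflate with a hindered base silylates even a tertiary alcohol; marking O11' now makes the hydroxyl created in step 21 the only free one.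

Step 20
Reactants: 31 11-(triethylsilyloxy)eudesm-4(15)-ene
Product: 32 4α,15-epoxy-11-(triethylsilyloxy)eudesmane
Conditions: mCPBA, NaHCO3, CH2Cl2, 0 °C
Reagents that add atoms: 3-chloroperbenzoic acid, O=C(OO)c1cccc(Cl)c1
Why: Prilezhaev epoxidation of the exocyclic alkene from the α-face, because the β-face approach is blocked by the 1,3-related axial C14' methyl; this puts the epoxide oxygen α (equatorial) on C4'.

Step 21
Reactants: 32 4α,15-epoxy-11-(triethylsilyloxy)eudesmane
Product: 33 11-(triethylsilyloxy)eudesman-4α-ol
Conditions: LiAlH4, THF, 0 °C to rt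
Reagents that add atoms: none
Why: Hydride opens the spiro-epoxide by SN2 attack at the unhindered CH2, so the oxygen stays on C4' with its α-configuration and C15' becomes the β-methyl; the tertiary silyl ether is inert under these conditions.

Step 22
Reactants: 33 11-(triethylsilyloxy)eudesman-4α-ol; 29 2-(trimethylsilyl)ethyl (13E)-15-bromolabda-8(17),13-dien-19-oate
Product: 35 2-(trimethylsilyl)ethyl (13E)-15-{[11-(triethylsilyloxy)eudesman-4α-yl]oxy}labda-8(17),13-dien-19-oate, via potassium alkoxide 34 (not isolated)
Conditions: 33 (excess), KH, 18-crown-6 (cat.), THF, 0 °C; then 29, Bu4NI (cat.), 0 °C to rt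
Reagents that add atoms: none
Why: Williamson ether synthesis: KH deprotonates the tertiary alcohol irreversibly and the crown-separated alkoxide displaces the primary allylic bromide by SN2, forming O–C15 without touching either stereogenic C–O carbon; the only ester present has no α-hydrogen and is shielded.

Step 23
Reactants: 35 2-(trimethylsilyl)ethyl (13E)-15-{[11-(triethylsilyloxy)eudesman-4α-yl]oxy}labda-8(17),13-dien-19-oate
Product: 36 (13E)-15-[(11-hydroxyeudesman-4α-yl)oxy]labda-8(17),13-dien-19-oic acid (CNP0156875.1)
Conditions: Bu4NF (excess), THF, rt to 40 °C; aq. NH4Cl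
Reagents that add atoms: none
Why: Fluoride attacks silicon: the silylethyl ester fragments to carboxylate, ethene and Me3SiF and the triethylsilyl ether is cleaved in the same flask; no acid or strong base is used, so the allylic tertiary ether, the 8(17)-alkene and all stereocentres are left untouched.

## Compound list

1 | methyl propionate | CCC(=O)OC | starting material
2 | (E)-1-methoxy-1-(trimethylsilyloxy)prop-1-ene | C/C=C(/O[Si](C)(C)C)OC | intermediate
3 | cyclohex-2-en-1-one | O=C1C=CCCC1 | starting material
4 | methyl 2-[(1R)-3-(trimethylsilyloxy)cyclohex-2-en-1-yl]propanoate (C4 epimers) | C1CC[C@@H](C(C)C(=O)OC)C=C1O[Si](C)(C)C | intermediate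
5 | methyl 2-[(1R)-2-[(dimethylamino)methyl]-3-oxocyclohexyl]propanoate | C1CC[C@@H](C(C)C(=O)OC)C(CN(C)C)C1=O | intermediate
6 | methiodide of 5 (trimethylammonium iodide) | C1CC[C@@H](C(C)C(=O)OC)C(C[N+](C)(C)C)C1=O.[I-] | intermediate
7 | methyl 2-[(1S)-2-methylidene-3-oxocyclohexyl]propanoate | C1CC[C@@H](C(C)C(=O)OC)C(=C)C1=O | intermediate
8 | acrolein (prop-2-enal) | C=CC=O | starting material
9 | lithium (3S)-3-(1-methoxy-1-oxopropan-2-yl)-2-methylcyclohex-1-en-1-olate | C1CC[C@@H](C(C)C(=O)OC)C(C)=C1O[Li] | intermediate
10 | methyl 2-[(1S,2R)-2-[(1R)-1-hydroxyprop-2-en-1-yl]-2-methyl-3-oxocyclohexyl]propanoate | C1CC[C@@H](C(C)C(=O)OC)[C@](C)([C@@H](C=C)O)C1=O | intermediate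
11 | (1R,4aS,8aR)-1-ethenyl-4,8a-dimethyloctahydro-1H-isochromene-3,8-dione (trans-fused keto lactone, 1α-vinyl, C4 epimers) | C1CC[C@@H]2[C@](C)([C@@H](C=C)OC(=O)C2C)C1=O | intermediate
12 | (1R,4aS,8aR)-1-ethenyl-8,8-(ethylenedioxy)-4,8a-dimethyloctahydro-1H-isochromen-3-one (key-step precursor; C9 dioxolane, 1α-vinyl, 5α-H, 10β-methyl, C4 epimers) | C1CC[C@@H]2[C@](C)([C@@H](C=C)OC(=O)C2C)C13OCCO3 | intermediate
13 | tert-butyldimethylsilyl ketene acetal of 12 (C19(OSi)=C4) | C1CC[C@@H]2[C@](C)([C@@H](C=C)OC(O[Si](C)(C)C(C)(C)C)=C2C)C13OCCO3 | intermediate
14 | tert-butyldimethylsilyl ester of 15 | C1CC[C@@H]2[C@](C)(C=CC[C@]2(C)C(=O)O[Si](C)(C)C(C)(C)C)C13OCCO3 | intermediate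
15 | (1S,4aS,8aR)-5,5-(ethylenedioxy)-1,4a-dimethyl-1,2,4a,5,6,7,8,8a-octahydronaphthalene-1-carboxylic acid (key-step product; C1=C2, 4α-methyl, 4β-carboxyl, 5α-H, 10β-methyl) | C1CC[C@@H]2[C@](C)(C=CC[C@]2(C)C(=O)O)C13OCCO3 | intermediate
16 | (1S,4aS,8aR)-5,5-(ethylenedioxy)-1,4a-dimethyldecahydronaphthalene-1-carboxylic acid | C1CC[C@@H]2[C@](C)(CCC[C@]2(C)C(=O)O)C13OCCO3 | intermediate
17 | (1S,4aS,8aR)-1,4a-dimethyl-5-oxodecahydronaphthalene-1-carboxylic acid | C1CC[C@@H]2[C@](C)(CCC[C@]2(C)C(=O)O)C1=O | intermediate
18 | 2-(trimethylsilyl)ethyl (1S,4aS,8aR)-1,4a-dimethyl-5-oxodecahydronaphthalene-1-carboxylate | C1CC[C@@H]2[C@](C)(CCC[C@]2(C)C(=O)OCC[Si](C)(C)C)C1=O | intermediate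
19 | 2-(trimethylsilyl)ethyl (1S,4aS,8aR)-1,4a-dimethyl-5-(trifluoromethylsulfonyloxy)-1,2,3,4,4a,7,8,8a-octahydronaphthalene-1-carboxylate | C=1CC[C@@H]2[C@](C)(CCC[C@]2(C)C(=O)OCC[Si](C)(C)C)C=1OS(=O)(=O)C(F)(F)F | intermediate
20 | 2-ethenyl-2-methyl-1,3-dioxolane | CC1(C=C)OCCO1 | starting material
21 | 9-[2-(2-methyl-1,3-dioxolan-2-yl)ethyl]-9-borabicyclo[3.3.1]nonane | CC1(CCB2C3CCCC2CCC3)OCCO1 | intermediate
22 | 2-(trimethylsilyl)ethyl 13,13-(ethylenedioxy)-14,15,17-trinorlabd-8-en-19-oate | C=1CC[C@@H]2[C@](C)(CCC[C@]2(C)C(=O)OCC[Si](C)(C)C)C=1CCC3(C)OCCO3 | intermediate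
23 | 2-(trimethylsilyl)ethyl 13,13-(ethylenedioxy)-8α-hydroxy-14,15,17-trinorlabdan-19-oate | O[C@@H]1CC[C@@H]2[C@](C)(CCC[C@]2(C)C(=O)OCC[Si](C)(C)C)[C@H]1CCC3(C)OCCO3 | intermediate
24 | 2-(trimethylsilyl)ethyl 13,13-(ethylenedioxy)-8-oxo-14,15,17-trinorlabdan-19-oate | O=C1CC[C@@H]2[C@](C)(CCC[C@]2(C)C(=O)OCC[Si](C)(C)C)[C@H]1CCC3(C)OCCO3 | intermediate
25 | 2-(trimethylsilyl)ethyl 13,13-(ethylenedioxy)-14,15-dinorlabd-8(17)-en-19-oate | C=C1CC[C@@H]2[C@](C)(CCC[C@]2(C)C(=O)OCC[Si](C)(C)C)[C@H]1CCC3(C)OCCO3 | intermediate
26 | 2-(trimethylsilyl)ethyl 13-oxo-14,15-dinorlabd-8(17)-en-19-oate | C=C1CC[C@@H]2[C@](C)(CCC[C@]2(C)C(=O)OCC[Si](C)(C)C)[C@H]1CCC(C)=O | intermediate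
27 | 15-ethyl 19-[2-(trimethylsilyl)ethyl] (13E)-labda-8(17),13-diene-15,19-dioate | C=C1CC[C@@H]2[C@](C)(CCC[C@]2(C)C(=O)OCC[Si](C)(C)C)[C@H]1CC/C(C)=C/C(=O)OCC | intermediate
28 | 2-(trimethylsilyl)ethyl (13E)-15-hydroxylabda-8(17),13-dien-19-oate | C=C1CC[C@@H]2[C@](C)(CCC[C@]2(C)C(=O)OCC[Si](C)(C)C)[C@H]1CC/C(C)=C/CO | intermediate
29 | 2-(trimethylsilyl)ethyl (13E)-15-bromolabda-8(17),13-dien-19-oate | C=C1CC[C@@H]2[C@](C)(CCC[C@]2(C)C(=O)OCC[Si](C)(C)C)[C@H]1CC/C(C)=C/CBr | intermediate
30 | β-eudesmol | C=C1CCC[C@]2(C)CC[C@@H](C(C)(C)O)C[C@H]21 | starting material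
31 | 11-(triethylsilyloxy)eudesm-4(15)-ene | C=C1CCC[C@]2(C)CC[C@@H](C(C)(C)O[Si](CC)(CC)CC)C[C@H]21 | intermediate
32 | 4α,15-epoxy-11-(triethylsilyloxy)eudesmane | C1O[C@@]12CCC[C@]3(C)CC[C@@H](C(C)(C)O[Si](CC)(CC)CC)C[C@H]32 | intermediate
33 | 11-(triethylsilyloxy)eudesman-4α-ol | O[C@]1(C)CCC[C@]2(C)CC[C@@H](C(C)(C)O[Si](CC)(CC)CC)C[C@H]21 | intermediate
34 | potassium 11-(triethylsilyloxy)eudesman-4α-olate | [K+].[O-][C@]1(C)CCC[C@]2(C)CC[C@@H](C(C)(C)O[Si](CC)(CC)CC)C[C@H]21 | intermediate
35 | 2-(trimethylsilyl)ethyl (13E)-15-{[11-(triethylsilyloxy)eudesman-4α-yl]oxy}labda-8(17),13-dien-19-oate | C=C1CC[C@@H]2[C@](C)(CCC[C@]2(C)C(=O)OCC[Si](C)(C)C)[C@H]1CC/C(C)=C/CO[C@]1(C)CCC[C@]2(C)CC[C@@H](C(C)(C)O[Si](CC)(CC)CC)C[C@H]21 | intermediate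
36 | (13E)-15-[(11-hydroxyeudesman-4α-yl)oxy]labda-8(17),13-dien-19-oic acid (CNP0156875.1) | C=C1CC[C@@H]2[C@](C)(CCC[C@]2(C)C(=O)O)[C@H]1CC/C(C)=C/CO[C@]1(C)CCC[C@]2(C)CC[C@@H](C(C)(C)O)C[C@H]21 | target

## Step count

- Total: 23 steps.
- Longest linear sequence: 20 steps (steps 1–18, 22 and 23).
- The eudesmane branch (steps 19–21) joins at step 22.

## Least certain steps and fallbacks

**Step 7 (key step).**
- What may go wrong: the hindered lactone enolate may be silylated on carbon, or revert by proton return or ketene formation, faster than the strained boat is reached. The rearrangement then stalls and the ketene acetal decomposes on prolonged heating.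

**Step 2.**
- What may go wrong: loss of enantioselectivity, because the unhindered propionate ketene acetal can react through an uncatalysed silyl-cation chain, and partial desilylation of 4, which would lose the regiochemical information.
- Fallback, chirality from a reagent-controlled ketone reduction and a [3,3] transfer. It does not start from 3 but from commercial 2-methylcyclohex-2-en-1-one F1, replaces steps 1–4 and returns at 7. Oxazaborolidine-catalysed borane reduction gives (S)-2-methylcyclohex-2-en-1-ol F2. Johnson–Claisen rearrangement with trimethyl orthopropionate (catalytic propionic acid, 140 °C) transfers the carbinol configuration suprafacially to C5 and gives methyl 2-[(1S)-2-methylcyclohex-2-en-1-yl]propanoate F3. mCPBA gives the epoxide F4. Diethylaluminium 2,2,6,6-tetramethylpiperidide (Et2Al(TMP)) removes a methyl hydrogen and isomerises it to the allylic alcohol with exocyclic methylene F5. Oxidation with MnO2 gives 7.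

**Step 5.**
- What may go wrong: poor facial selectivity at the aldehyde carbon (C1), because a tetrasubstituted lithium enolate gives a loose transition state; retro-aldol before the lactone closes; competing 1,2-reduction of the enone.
- Fallback, C1 set by a reagent-controlled reduction instead of the aldol, setting out from 7 and returning at 12. Enolate 9 is generated as in step 5 but alkylated with allyl bromide to the trans allyl ketone F6. Ketalisation as in step 6 gives the dioxolane F7. SeO2/t-BuOOH oxidises the allylic C1 position to the epimeric allylic alcohols F8. Dess–Martin oxidation converges them on the vinyl ketone F9. Oxazaborolidine-catalysed borane reduction gives the (1R)-alcohol F10, which lactonises with a trace of acid, losing methanol, to 12.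

**Step 11.**
- What may go wrong: slow oxidative addition into the neopentyl-type enol triflate, so that triflate hydrolysis and protodeboronation of 21 overtake the coupling.
- Fallback, setting out from 18 and returning at 22. The organocerium reagent from 2-(2-bromoethyl)-2-methyl-1,3-dioxolane (Mg, then CeCl3) adds to the C9 ketone to give the tertiary alcohol F11. Dehydration with SOCl2/pyridine gives 22; any Δ9(11) isomer has to be separated.

**Step 22.**
- What may go wrong: elimination of HBr from the allylic bromide by the hindered, strongly basic alkoxide (1,4-elimination to a diene) and low conversion of a precious electrophile.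
- Fallback, catalytic allylic substitution instead of SN2 with a basic alkoxide, setting out from 28 and 33 and returning at 35. Methyl chloroformate/pyridine converts 28 into the allylic methyl carbonate F12. 33 is converted with Et2Zn into its ethylzinc alkoxide F13, which attacks the unsubstituted terminus C15 of the π-allyl complex formed from F12 with Pd(OAc)2 and a biaryl phosphine, giving 35.

## Further compounds

F1 | step 2 | 2-methylcyclohex-2-en-1-one | CC1=CCCCC1=O
F2 | step 2 | (S)-2-methylcyclohex-2-en-1-ol | C1CCC=C(C)[C@H]1O
F3 | step 2 | methyl 2-[(1S)-2-methylcyclohex-2-en-1-yl]propanoate | C1CC[C@@H](C(C)C(=O)OC)C(C)=C1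
F4 | step 2 | methyl 2-[(2S)-1-methyl-7-oxabicyclo[4.1.0]heptan-2-yl]propanoate (epoxide of F3) | C1CC[C@@H](C(C)C(=O)OC)C2(C)OC12
F5 | step 2 | methyl 2-[(1S)-3-hydroxy-2-methylidenecyclohexyl]propanoate | C1CC[C@@H](C(C)C(=O)OC)C(=C)C1O
F6 | step 5 | methyl 2-[(1S,2S)-2-methyl-3-oxo-2-(prop-2-en-1-yl)cyclohexyl]propanoate (allyl trans to C4) | C1CC[C@@H](C(C)C(=O)OC)[C@](C)(CC=C)C1=O
F7 | step 5 | ethylene ketal of F6 | C1CC[C@@H](C(C)C(=O)OC)[C@](C)(CC=C)C13OCCO3
F8 | step 5 | C1-epimeric allylic alcohols from F7 | C1CC[C@@H](C(C)C(=O)OC)[C@](C)(C(O)C=C)C13OCCO3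
F9 | step 5 | vinyl ketone from F8 | C1CC[C@@H](C(C)C(=O)OC)[C@](C)(C(=O)C=C)C13OCCO3
F10 | step 5 | (1R)-allylic alcohol (hydroxy ester form of 12) | C1CC[C@@H](C(C)C(=O)OC)[C@](C)([C@@H](C=C)O)C13OCCO3
F11 | step 11 | 2-(trimethylsilyl)ethyl 13,13-(ethylenedioxy)-9-hydroxy-14,15,17-trinorlabdan-19-oate (tertiary alcohol) | C1CC[C@@H]2[C@](C)(CCC[C@]2(C)C(=O)OCC[Si](C)(C)C)C1(O)CCC3(C)OCCO3
F12 | step 22 | 2-(trimethylsilyl)ethyl (13E)-15-(methoxycarbonyloxy)labda-8(17),13-dien-19-oate | C=C1CC[C@@H]2[C@](C)(CCC[C@]2(C)C(=O)OCC[Si](C)(C)C)[C@H]1CC/C(C)=C/COC(=O)OC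
F13 | step 22 | ethylzinc 11-(triethylsilyloxy)eudesman-4α-olate | CC[Zn]O[C@]1(C)CCC[C@]2(C)CC[C@@H](C(C)(C)O[Si](CC)(CC)CC)C[C@H]21
A1 | alternative 1 | trans-decalin C3 ketone with 8(17)-methylene, C12 acetate and axial C19 8-phenylmenthyl ester | C=C1CC[C@@H]2[C@](C)(CCC(=O)[C@]2(C)C(=O)O[C@@H]3C[C@H](C)CC[C@H]3C(C)(C)c3ccccc3)[C@H]1CCOC(C)=O
A2 | alternative 1 | 8-phenylmenthyl (6E,10E)-13-acetoxy-2,7,11-trimethyl-3-oxotrideca-6,10-dienoate | CC(C(=O)CC/C(C)=C/CC/C(C)=C/CCOC(C)=O)C(=O)O[C@@H]1C[C@H](C)CC[C@H]1C(C)(C)c2ccccc2
A3 | alternative 2 | eudesm-1-en-11-ol 4-prenyl ether | CC(C)=CCO[C@]1(C)CC=C[C@]2(C)CC[C@@H](C(C)(C)O)C[C@H]21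
A4 | alternative 2 | elemol | C=C[C@]1(C)CC[C@@H](C(C)(C)O)C[C@H]1C(C)=C
A5 | alternative 2 | prenol (3-methylbut-2-en-1-ol) | CC(C)=CCO
A6 | alternative 3 | 11'-O-triethylsilyl methyl ester of the target | C=C1CC[C@@H]2[C@](C)(CCC[C@]2(C)C(=O)OC)[C@H]1CC/C(C)=C/CO[C@]1(C)CCC[C@]2(C)CC[C@@H](C(C)(C)O[Si](CC)(CC)CC)C[C@H]21
A7 | alternative 3 | methyl 15,16-dinorlabd-8(17)-en-13-yn-19-oate | C=C1CC[C@@H]2[C@](C)(CCC[C@]2(C)C(=O)OC)[C@H]1CCC#C
A8 | alternative 3 | 4α-(chloromethoxy)-11-(triethylsilyloxy)eudesmane | ClCO[C@]1(C)CCC[C@]2(C)CC[C@@H](C(C)(C)O[Si](CC)(CC)CC)C[C@H]21
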